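**Retrosynthetic overview**
1. Last bond C6–C7 (seven-membered ring): the isopropenyl carbon C6 is turned by Fe–H hydrogen-atom transfer into a nucleophilic tertiary radical (a carbanion equivalent at a carbon that is an acceptor site in polar chemistry) and adds to the C7 N-tosylhydrazone of a bicyclo[3.1.1]heptenedione; loss of TsH and N2 leaves C7–H.
2. Enone: exo-to-endo alkene shift and allylic oxidation (C11) of the cycloadduct.
3. Six- and four-membered rings together: intramolecular vinylketene–alkene [2+2] of an acyclic (2E,6E)-trienoic acid that already carries both isovalerates.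
4. Side chain: Paterson aldol (chain C8), then 1,3-anti reduction (chain C10), on 8-oxo methyl geranate and methyl isopropenyl ketone.
5. Ring order: 6 + 4 in one step, then 7.

Assumption: ring compounds use the tricyclo[5.4.0.0(2,8)]undecane locants of the target (C1, C2, C7, C8 = cyclobutane; C9=C10–C11(=O) = enone bridge; C3–C6 = four-carbon bridge); chain locant n of the acyclic precursors becomes ring locant n+6 (n = 1–5) or n−5 (n = 6–11); commercial methyl geranate is taken as the (2E) isomer.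

**Step 1**
Reactants: 1 methyl (2E)-3,7-dimethylocta-2,6-dienoate (methyl geranate)
Product: 2 methyl (2E,6E)-3,7-dimethyl-8-oxoocta-2,6-dienoate
Conditions: SeO2 (1.1 equiv), 1,4-dioxane, 90 °C
Reagents that add atoms: selenium dioxide, O=[Se]=O
Why: Riley oxidation (ene then [2,3]-shift) attacks only the (E)-methyl of the electron-rich 6,7-alkene and gives the (E)-enal; no stereocentre is formed.

**Step 2**
Reactants: 2 methyl (2E,6E)-3,7-dimethyl-8-oxoocta-2,6-dienoate; 3 3-methylbut-3-en-2-one
Product: 6 methyl (2E,6E,8R)-8-hydroxy-3,7,11-trimethyl-10-oxododeca-2,6,11-trienoate, via diisopinocampheylboron enolate 4 (not isolated), via boron aldolate 5 (not isolated)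
Conditions: 3, (−)-Ipc2BCl, Et3N, Et2O, −78 to 0 °C; then 2, −78 to −20 °C; H2O2, MeOH/pH 7 buffer, 0 °C
Reagents that add atoms: none
Why: Paterson boron aldol: the methyl group of 3 is enolised regioselectively and the Ipc2B enolate adds to the Re face of the enal (boat transition state) to set 8R (ring C3); I am not certain of the facial sense for this reagent enantiomer, so (+)-Ipc2BCl is used instead if the adduct proves to be 8S, and the ee of about 85–90% can be raised by salt recrystallisation of acid 8.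

**Step 3**
Reactants: 6 methyl (2E,6E,8R)-8-hydroxy-3,7,11-trimethyl-10-oxododeca-2,6,11-trienoate
Product: 7 methyl (2E,6E,8R,10R)-8,10-dihydroxy-3,7,11-trimethyldodeca-2,6,11-trienoate
Conditions: Me4NBH(OAc)3, MeCN/AcOH 1:1, −30 °C
Reagents that add atoms: none
Why: Evans–Saksena reduction: the C8 alkoxide binds boron and delivers hydride intramolecularly through a chair transition state, giving the 1,3-anti diol and setting 10R (ring C5) by 1,2-reduction of the enone carbonyl.

**Step 4**
Reactants: 7 methyl (2E,6E,8R,10R)-8,10-dihydroxy-3,7,11-trimethyldodeca-2,6,11-trienoate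
Product: 8 (2E,6E,8R,10R)-8,10-dihydroxy-3,7,11-trimethyldodeca-2,6,11-trienoic acid
Conditions: LiOH·H2O, THF/MeOH/H2O, rt; then 1 M HCl to pH 3, 0 °C
Reagents that add atoms: lithium hydroxide, [Li+].[OH-]
Why: Saponification of the methyl ester before the base-labile isovalerates are introduced; no stereocentre is touched.

**Step 5**
Reactants: 8 (2E,6E,8R,10R)-8,10-dihydroxy-3,7,11-trimethyldodeca-2,6,11-trienoic acid; 9 3-methylbutanoyl chloride (isovaleryl chloride)
Product: 11 (2E,6E,8R,10R)-3,7,11-trimethyl-8,10-bis[(3-methylbutanoyl)oxy]dodeca-2,6,11-trienoic acid, via mixed anhydride 10 (not isolated)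
Conditions: 9 (3.5 equiv), pyridine, DMAP (cat.), CH2Cl2, 0 °C to rt; then H2O/THF, rt
Reagents that add atoms: none
Why: DMAP-catalysed acylation installs both target esters with retention at C8 and C10, and water cleaves the transient mixed anhydride at its more electrophilic isovaleryl carbonyl to return the free acid.

**Step 6**
Reactants: 11 (2E,6E,8R,10R)-3,7,11-trimethyl-8,10-bis[(3-methylbutanoyl)oxy]dodeca-2,6,11-trienoic acid
Product: 14 (1R,3R)-4-methyl-1-[(1R,5S,7S)-7-methyl-2-methylidene-6-oxobicyclo[3.1.1]heptan-7-yl]pent-4-ene-1,3-diyl bis(3-methylbutanoate), via acid chloride 12 (not isolated), via vinylketene 13 (not isolated)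
Conditions: (COCl)2, DMF (cat.), CH2Cl2, 0 °C to rt, concentrate; then Et3N (3 equiv), toluene, 110 °C, slow addition (0.005 M)
Reagents that add atoms: none
Why: Snider-type intramolecular vinylketene–alkene [2+2]: the ketene carbonyl carbon bonds to the less substituted alkene carbon (crossed mode, bicyclo[3.1.1]) and suprafacial addition to the (6E)-alkene places the 7-methyl syn to the three-carbon bridge and the side chain towards the cyclobutanone; the absolute sense comes from 1,2-induction by the C8 stereocentre, whose selectivity is expected to be modest and whose direction I cannot predict with confidence, so the two diastereomers are separated by chromatography.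

**Step 7**
Reactants: 14 bicyclic ketone with exocyclic methylidene
Product: 15 (1R,3R)-1-[(1R,5S,7S)-2,7-dimethyl-6-oxobicyclo[3.1.1]hept-2-en-7-yl]-4-methylpent-4-ene-1,3-diyl bis(3-methylbutanoate)
Conditions: RhCl3·3H2O (5 mol %), EtOH, 60 °C, short reaction time
Reagents that add atoms: none
Why: Rh–H addition/β-hydride elimination moves the strained exocyclic alkene into the ring (β-pinene to α-pinene type isomerisation), while the isopropenyl group mainly undergoes a degenerate shift; no stereocentre changes.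

**Step 8**
Reactants: 15 bicyclic ketone with endocyclic alkene
Product: 16 (1R,3R)-1-[(1R,5R,7R)-2,7-dimethyl-4,6-dioxobicyclo[3.1.1]hept-2-en-7-yl]-4-methylpent-4-ene-1,3-diyl bis(3-methylbutanoate)
Conditions: CrO3, 3,5-dimethylpyrazole, CH2Cl2, −20 °C
Reagents that add atoms: chromium trioxide, O=[Cr](=O)=O
Why: Salmond allylic oxidation converts the only ring allylic CH2 into the enone carbonyl (α-pinene to verbenone type); the bridgehead allylic C–H is inert and no stereocentre is affected.

**Step 9**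
Reactants: 16 enone-cyclobutanone
Product: 17 cyclobutanone N-tosylhydrazone of 16 (C=N–NHTs at bicyclo C6, future ring C7)
Conditions: TsNHNH2 (1.05 equiv), MeOH, rt
Reagents that add atoms: 4-methylbenzenesulfonohydrazide, Cc1ccc(cc1)S(=O)(=O)NN
Why: Hydrazone condensation occurs selectively at the strained, unconjugated cyclobutanone rather than at the hindered conjugated enone carbonyl.

**Step 10**
Reactants: 17 cyclobutanone N-tosylhydrazone
Product: 19 (1R,2R,3R,5R,7S,8R)-2,6,6,9-tetramethyl-11-oxotricyclo[5.4.0.0(2,8)]undec-9-ene-3,5-diyl bis(3-methylbutanoate) (target), via sulfonyl hydrazide 18 (not isolated)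
Conditions: Fe(acac)3 (20 mol %), PhSiH3 (2.5 equiv), EtOH/THF, 60 °C, 0.01 M; then NaOAc (cat.), MeOH, 65 °C
Reagents that add atoms: none
Why: Proposed new method: Fe–H hydrogen-atom transfer (Mukaiyama-type) to the isopropenyl group makes C6 a nucleophilic tertiary radical, which adds 7-exo to the electrophilic C7=N carbon from the only face the C2 tether can reach (so two acceptor carbons are joined and C7 is fixed with the new bond anti to the enone bridge), and the resulting hydrazide 18 loses toluenesulfinic acid and N2 (alkyldiazene fragmentation) to leave C7–H; the closest known reactions are Fe-catalysed alkene–sulfonylhydrazone reductive couplings forming 5- and 6-membered rings, alkene hydromethylation via formaldehyde sulfonylhydrazone, and radical cyclisations onto N-aziridinylimines.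

**Compound list**
1 | methyl (2E)-3,7-dimethylocta-2,6-dienoate | COC(=O)/C=C(\C)CCC=C(C)C | starting material
2 | methyl (2E,6E)-3,7-dimethyl-8-oxoocta-2,6-dienoate | COC(=O)/C=C(\C)CC/C=C(\C)C=O | intermediate
3 | 3-methylbut-3-en-2-one | CC(=O)C(C)=C | starting material
4 | diisopinocampheylboron enolate of 3 | C=C(OB([C@@H]1C[C@@H]2C[C@H]([C@H]1C)C2(C)C)[C@@H]1C[C@@H]2C[C@H]([C@H]1C)C2(C)C)C(C)=C | intermediate (not isolated)
5 | boron aldolate of 6 | COC(=O)/C=C(\C)CC/C=C(\C)[C@H](OB([C@@H]1C[C@@H]2C[C@H]([C@H]1C)C2(C)C)[C@@H]1C[C@@H]2C[C@H]([C@H]1C)C2(C)C)CC(=O)C(C)=C | intermediate (not isolated)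
6 | methyl (2E,6E,8R)-8-hydroxy-3,7,11-trimethyl-10-oxododeca-2,6,11-trienoate | COC(=O)/C=C(\C)CC/C=C(\C)[C@H](O)CC(=O)C(C)=C | intermediate
7 | methyl (2E,6E,8R,10R)-8,10-dihydroxy-3,7,11-trimethyldodeca-2,6,11-trienoate | COC(=O)/C=C(\C)CC/C=C(\C)[C@H](O)C[C@@H](O)C(C)=C | intermediate
8 | (2E,6E,8R,10R)-8,10-dihydroxy-3,7,11-trimethyldodeca-2,6,11-trienoic acid | OC(=O)/C=C(\C)CC/C=C(\C)[C@H](O)C[C@@H](O)C(C)=C | intermediate
9 | 3-methylbutanoyl chloride | CC(C)CC(=O)Cl | starting material
10 | mixed anhydride of 11 with 3-methylbutanoic acid | CC(C)CC(=O)OC(=O)/C=C(\C)CC/C=C(\C)[C@H](OC(=O)CC(C)C)C[C@@H](OC(=O)CC(C)C)C(C)=C | intermediate (not isolated)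
11 | (2E,6E,8R,10R)-3,7,11-trimethyl-8,10-bis[(3-methylbutanoyl)oxy]dodeca-2,6,11-trienoic acid | OC(=O)/C=C(\C)CC/C=C(\C)[C@H](OC(=O)CC(C)C)C[C@@H](OC(=O)CC(C)C)C(C)=C | intermediate
12 | acid chloride of 11 | ClC(=O)/C=C(\C)CC/C=C(\C)[C@H](OC(=O)CC(C)C)C[C@@H](OC(=O)CC(C)C)C(C)=C | intermediate (not isolated)
13 | (6E,8R,10R)-7,11-dimethyl-3-methylidene-8,10-bis[(3-methylbutanoyl)oxy]dodeca-1,6,11-trien-1-one (vinylketene) | O=C=CC(=C)CC/C=C(\C)[C@H](OC(=O)CC(C)C)C[C@@H](OC(=O)CC(C)C)C(C)=C | intermediate (not isolated)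
14 | (1R,3R)-4-methyl-1-[(1R,5S,7S)-7-methyl-2-methylidene-6-oxobicyclo[3.1.1]heptan-7-yl]pent-4-ene-1,3-diyl bis(3-methylbutanoate) | C=C1CC[C@@H]2C(=O)[C@H]1[C@@]2(C)[C@H](OC(=O)CC(C)C)C[C@@H](OC(=O)CC(C)C)C(C)=C | intermediate
15 | (1R,3R)-1-[(1R,5S,7S)-2,7-dimethyl-6-oxobicyclo[3.1.1]hept-2-en-7-yl]-4-methylpent-4-ene-1,3-diyl bis(3-methylbutanoate) | CC1=CC[C@@H]2C(=O)[C@H]1[C@@]2(C)[C@H](OC(=O)CC(C)C)C[C@@H](OC(=O)CC(C)C)C(C)=C | intermediate
16 | (1R,3R)-1-[(1R,5R,7R)-2,7-dimethyl-4,6-dioxobicyclo[3.1.1]hept-2-en-7-yl]-4-methylpent-4-ene-1,3-diyl bis(3-methylbutanoate) | CC1=CC(=O)[C@@H]2C(=O)[C@H]1[C@@]2(C)[C@H](OC(=O)CC(C)C)C[C@@H](OC(=O)CC(C)C)C(C)=C | intermediate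
17 | cyclobutanone N-tosylhydrazone of 16 | CC1=CC(=O)[C@@H]2C(=NNS(=O)(=O)c3ccc(C)cc3)[C@H]1[C@@]2(C)[C@H](OC(=O)CC(C)C)C[C@@H](OC(=O)CC(C)C)C(C)=C | intermediate
18 | tricyclic C7 N'-tosylhydrazide (C6–C7 bond closed; NHNHTs on C7 syn to the enone bridge) | CC1=CC(=O)[C@@H]2[C@]3(NNS(=O)(=O)c4ccc(C)cc4)[C@H]1[C@@]2(C)[C@H](OC(=O)CC(C)C)C[C@@H](OC(=O)CC(C)C)C3(C)C | intermediate (not isolated)
19 | (1R,2R,3R,5R,7S,8R)-2,6,6,9-tetramethyl-11-oxotricyclo[5.4.0.0(2,8)]undec-9-ene-3,5-diyl bis(3-methylbutanoate) | CC1=CC(=O)[C@@H]2[C@@H]3[C@H]1[C@@]2(C)[C@H](OC(=O)CC(C)C)C[C@@H](OC(=O)CC(C)C)C3(C)C | target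

**Totals and risks**
Total step count: 10. Longest linear sequence: 10 (1 to 19).

Three steps most likely to fail:

Step 6 (ketene [2+2]: yield with an alkene carrying an allylic acyloxy group, and facial selectivity relative to C8). The fallback sets out from 7 and returns at 14, and changes the stereocontrol element from an acyloxy to a large silyloxy group. Diol 7 is silylated (TBSOTf, 2,6-lutidine) to the bis-TBS ether methyl ester F1 and saponified to the bis-TBS acid F2. Oxalyl chloride gives the bis-TBS acid chloride F3, and Et3N in hot toluene gives the bis-TBS vinylketene F4, which cyclises to the bis-TBS bicyclic ketone F5; the bulky C8 silyloxy group should sit anti to the incoming ketene. HF·pyridine then frees the diol ketone F6, which is acylated with 9 to give 14.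

Step 7 (the Rh–H catalyst may also move the side-chain alkene towards the enol ester). The fallback sets out from 14 and returns at 15 by a pericyclic relay with no metal hydride. Liquid SO2 in CH2Cl2 undergoes an ene reaction with the exocyclic alkene to give the primary allylic sulfinic acid F7. A [1,3]-sigmatropic shift gives the secondary allylic sulfinic acid F8, and retro-ene loss of SO2 delivers 15; the isopropenyl group can only undergo a degenerate shift by this path.

Step 10 (the 7-exo radical addition to the hydrazone may lose to simple reduction of the C6 radical). The fallback sets out from 16 and returns at 19. Dione 16 itself is treated with Fe(acac)3/PhSiH3, so that the C6 radical adds to the cyclobutanone carbonyl (alkene–ketone reductive coupling) and gives the tricyclic tertiary cyclobutanol F9. Acylation with methyl oxalyl chloride/DMAP gives the methyl oxalate F10, and radical deoxygenation with Bu3SnH/AIBN leaves C7–H, giving 19.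

**Further compounds**
F1 | step 6 | methyl (2E,6E,8R,10R)-8,10-bis(tert-butyldimethylsilyloxy)-3,7,11-trimethyldodeca-2,6,11-trienoate | COC(=O)/C=C(\C)CC/C=C(\C)[C@H](O[Si](C)(C)C(C)(C)C)C[C@@H](O[Si](C)(C)C(C)(C)C)C(C)=C
F2 | step 6 | (2E,6E,8R,10R)-8,10-bis(tert-butyldimethylsilyloxy)-3,7,11-trimethyldodeca-2,6,11-trienoic acid | OC(=O)/C=C(\C)CC/C=C(\C)[C@H](O[Si](C)(C)C(C)(C)C)C[C@@H](O[Si](C)(C)C(C)(C)C)C(C)=C
F3 | step 6 | acid chloride of F2 | ClC(=O)/C=C(\C)CC/C=C(\C)[C@H](O[Si](C)(C)C(C)(C)C)C[C@@H](O[Si](C)(C)C(C)(C)C)C(C)=C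
F4 | step 6 | bis-TBS vinylketene | O=C=CC(=C)CC/C=C(\C)[C@H](O[Si](C)(C)C(C)(C)C)C[C@@H](O[Si](C)(C)C(C)(C)C)C(C)=C
F5 | step 6 | bis-TBS ether of the bicyclic ketone (14 with OTBS in place of both esters) | C=C1CC[C@@H]2C(=O)[C@H]1[C@@]2(C)[C@H](O[Si](C)(C)C(C)(C)C)C[C@@H](O[Si](C)(C)C(C)(C)C)C(C)=C
F6 | step 6 | 7-[(1R,3R)-1,3-dihydroxy-4-methylpent-4-enyl]-7-methyl-2-methylidenebicyclo[3.1.1]heptan-6-one | C=C1CC[C@@H]2C(=O)[C@H]1[C@@]2(C)[C@H](O)C[C@@H](O)C(C)=C
F7 | step 7 | primary allylic sulfinic acid (SO2 ene adduct of 14; CH2SO2H on the ring alkene carbon) | OS(=O)CC1=CC[C@@H]2C(=O)[C@H]1[C@@]2(C)[C@H](OC(=O)CC(C)C)C[C@@H](OC(=O)CC(C)C)C(C)=C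
F8 | step 7 | secondary allylic sulfinic acid (SO2H on bicyclo C3, exocyclic methylidene; C3 epimers) | C=C1C(S(=O)O)C[C@@H]2C(=O)[C@H]1[C@@]2(C)[C@H](OC(=O)CC(C)C)C[C@@H](OC(=O)CC(C)C)C(C)=C
F9 | step 10 | tricyclic tertiary cyclobutanol (19 with OH on C7 in place of H) | CC1=CC(=O)[C@@H]2[C@]3(O)[C@H]1[C@@]2(C)[C@H](OC(=O)CC(C)C)C[C@@H](OC(=O)CC(C)C)C3(C)C
F10 | step 10 | methyl oxalate of F9 | CC1=CC(=O)[C@@H]2[C@]3(OC(=O)C(=O)OC)[C@H]1[C@@]2(C)[C@H](OC(=O)CC(C)C)C[C@@H](OC(=O)CC(C)C)C3(C)C
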